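(The runs were generated by integration for an exercise, noise included.)

1. The easy step is to divide left-handed product by right-handed product at the earliest reading of the runs below.

| setting | dusk | dawn | flask |
|---|---|---|---|
| left-handed substrate | 0.16 M | 0.16 M | 0.16 M |
| right-handed substrate | 0.16 M | 0.16 M | 0.16 M |
| solid reagent | 4.2 equiv | 6.6 equiv | 3.00 equiv |
| remark | run made earlier | run made earlier |  |
| time |  |  | 10 d |

| run | time / d | left-handed product / % | right-handed product / % | left-handed substrate / % |
|---|---|---|---|---|
| dusk | 0.833 | 2.4 | 0.2 | 48.3 |
| dusk | 2.00 | 7.4 | 2.1 | 44.6 |
| dusk | 4.00 | 16.7 | 6.4 | 38.1 |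
| dusk | 6.00 | 25.2 | 9.6 | 32.4 |
| dawn | 0.500 | 0.1 | 0 | 49.9 |
| dawn | 1.04 | 3.4 | 0 | 48.0 |
| dawn | 2.50 | 9.7 | 3.6 | 43.3 |
| dawn | 6.00 | 25.3 | 8.2 | 31.4 |

(standard deviation of a reading: 0.5 percentage points)

- partner is single-handed; left-handed substrate and right-handed substrate are mirror images of each other, charged as a racemate, each of them at the stated concentration
- solid reagent is a solid; its amount is given per volume of the solution
- what was read earlier has a scatter of 0.5 percentage points, one standard deviation
- at the start none of the solid reagent is in solution
- an excess is the difference of the two amounts in percent of their sum
- an excess is below zero if the other one leads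
- the handed part of partner does not stay in what it makes, so the products of the two hands are mirror images too

1. excess of left-handed product over right-handed product in the product at 5.0 h
2. excess of left-handed product over right-handed product in the product at 10 d
3. part of the left-handed substrate and right-handed substrate charged together that has reacted at 10 d

2. In the dusk run at 0.833 d that ratio is 12.0, and its common logarithm is 1.08. The rule stops at the scatter, though. That right-handed product reading is 0.400 of one standard deviation, so I cannot trust this ratio. In the dawn run at 6.00 d, the right-handed product reading is 16.4 standard deviations.

3. I therefore pool the last readings of both runs. The selectivity factor s is the summed left-handed product over the summed right-handed product: 2.84, with a common logarithm of 0.453.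

4. In the dusk run at 6.00 d, c(left-handed substrate) reads 32.4%, and the balance gives c(right-handed substrate) as 32.8%. Left-handed substrate and product together make 57.6%, more than half the charge, so the hands interconvert. I assume that each hand reacts with the same partner, at a rate proportional to c(partner) and to its own substrate. Then c(partner) and the equal substrate concentrations cancel from the rate ratio, and s holds for as long as the substrates stay equal. My reckoning for both asked times is an excess of 47.9%.

5. The forecast gives an excess of 100% at 5.0 h, because “only left product can have formed”, then an excess of 46% and 57% reacted at 10 d. It differs from my reckoning at 5.0 h.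

6. The flask gives 48.2% at 5.0 h, 48.0% at 10 d, and 53.8% reacted.

    partner ⇌ dormant form (K = 1.50, k = 0.00305 h⁻¹)
    partner + left-handed substrate → left-handed product (k = 0.0895 M⁻¹ h⁻¹)
    partner + right-handed substrate → right-handed product (k = 0.0313 M⁻¹ h⁻¹)
    2 partner → homo dimer (k = 0.0583 M⁻¹ h⁻¹)
    left-handed substrate ⇌ right-handed substrate (k = 0.465 h⁻¹)
    solid reagent ⇌ partner, rate k6*(cs6 - [partner]) while solid is left; crystals form when [partner] > cs6 (solubility = 0.100 M, k = 0.0312 h⁻¹)

In this flask at 4.28 d, the making of left-handed product uses left-handed substrate at 0.011 of the forward rate of its loss to right-handed substrate. At 10.0 d, this flask holds 14.0% right-handed product; multiplied by s, that gives 39.8% left-handed product, and the flask holds 39.8%. At its end, the neighbour charged with 0.750 equiv of solid reagent holds 6.89% right-handed product; multiplied by s, that gives 19.6%, and that neighbour holds 19.7% left-handed product.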